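**Retrosynthetic overview**
- The last bond made is the third C–Br bond: one ortho-bromination of ring B of 2,6-dibromo-4-(4-hydroxybenzyl)phenol. Ring A has no open ortho or para position.
- The key disconnection is the CH2–aryl bond. It is made by a new metal-free ipso-deborylative 1,6-arylation of the ring A para-quinone methide with potassium trifluoro(4-hydroxyphenyl)borate (ring B).
- The quinone methide comes from 3,5-dibromo-4-hydroxybenzyl alcohol, made from 3,5-dibromo-4-hydroxybenzaldehyde. The trifluoroborate comes from 4-hydroxyphenylboronic acid.
- No ring is formed. Rings A and B are bought as benzene rings and are joined through the CH2 carbon in step 3.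

Assumption: the target has no stereocentre or other stereogenic element and its SMILES carries no stereodescriptor. It is achiral, so the request for a single enantiomer is met by the compound itself.

**Step 1**
Reactants: 1 3,5-dibromo-4-hydroxybenzaldehyde
Product: 2 2,6-dibromo-4-(hydroxymethyl)phenol
Conditions: NaBH4 (1.2 equiv), THF/MeOH 4:1, 0 °C, 1 h; then 1 M HCl to pH 4 at 0 °C
Reagents that add atoms: none
Why: Borohydride 1,2-reduction of the aldehyde (carbonyl hydride reduction) leaves the aryl bromides and the phenol untouched, the cold and brief work-up avoids premature quinone methide formation, and no stereocentre is created.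

**Step 2**
Reactants: 3 4-hydroxyphenylboronic acid
Product: 4 potassium trifluoro(4-hydroxyphenyl)borate
Conditions: KHF2 (3.5 equiv, 4.5 M aq), MeOH, 25 °C, 1 h; evaporate, extract with hot acetone, precipitate with Et2O
Reagents that add atoms: potassium hydrogen difluoride, F.[F-].[K+]
Why: Conversion of a boronic acid into its trifluoroborate with KHF2 is a general ligand exchange at boron that tolerates a free phenol and gives a crystalline, monomeric, anionic aryl donor.

**Step 3**
Reactants: 2 2,6-dibromo-4-(hydroxymethyl)phenol; 4 potassium trifluoro(4-hydroxyphenyl)borate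
Product: 7 2,6-dibromo-4-[(4-hydroxyphenyl)methyl]phenol, via quinone methide 5 (not isolated), via ipso-borate dienone 6 (not isolated)
Conditions: HBF4·OEt2 (5 mol %), (CF3)2CHOH (HFIP, 0.1 M), 25 °C, PFA vessel; 2 added over 2 h to 4 (1.5 equiv)
Reagents that add atoms: none
Why: Proposed new method: this is a metal-free dehydrative ipso-benzylation, that is, a deborylative 1,6-arylation of a δ-unsubstituted para-quinone methide by an aryltrifluoroborate, run with only a catalytic acid initiator. HFIP and the trace acid ionise 2 to quinone methide 5, which reacts in its hydrogen-bonded or O-protonated form. The boron-bearing carbon of 4 is the most nucleophilic ring position because it is para to OH and because the C–B(ate) σ bond stabilises the developing cyclohexadienyl cation by hyperconjugation (the boron counterpart of ipso-desilylation). Attack there gives dienone 6, and loss of BF3 rearomatises ring B to 7. The BF3 takes up the water released in the ionisation and ends as K[BF3(OH)], so the acid initiator is never consumed. Ring A has no free ortho or para C–H and cannot act as the nucleophile, and no low-valent metal is present, so both C–Br bonds survive. Any protodeboronated 4 (phenol) can still be benzylated, mainly para, to the same product. The closest known reaction types are the acid-promoted substitution of benzhydryl alcohols and acetals by organotrifluoroborates and the Friedel–Crafts 1,6-addition of arenes to stabilised δ-aryl para-quinone methides. Neither has been shown on a primary, halogenated 4-hydroxybenzyl alcohol with ipso regiocontrol.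

**Step 4**
Reactants: 7 2,6-dibromo-4-[(4-hydroxyphenyl)methyl]phenol
Product: 8 2,6-dibromo-4-[(3-bromo-4-hydroxyphenyl)methyl]phenol (target)
Conditions: NBS (1.00 equiv, added over 20 min), TsOH·H2O (10 mol %), MeOH, 0 to 25 °C, 30 min
Reagents that add atoms: N-bromosuccinimide, O=C1CCC(=O)N1Br
Why: In this electrophilic aromatic substitution (acid-promoted ortho-bromination of a para-substituted phenol with NBS), ring A has no open ortho or para site, the two positions ortho to the OH of ring B are equivalent, and the first bromine deactivates ring B enough for one equivalent of NBS to stop at the monobromide.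

**Compound list**
1 | 3,5-dibromo-4-hydroxybenzaldehyde | O=Cc1cc(Br)c(O)c(Br)c1 | starting material
2 | 2,6-dibromo-4-(hydroxymethyl)phenol | OCc1cc(Br)c(O)c(Br)c1 | intermediate
3 | 4-hydroxyphenylboronic acid | OB(O)c1ccc(O)cc1 | starting material
4 | potassium trifluoro(4-hydroxyphenyl)borate | [K+].F[B-](F)(F)c1ccc(O)cc1 | intermediate
5 | 2,6-dibromo-4-methylidenecyclohexa-2,5-dien-1-one (quinone methide) | C=C1C=C(Br)C(=O)C(Br)=C1 | intermediate
6 | potassium {1-[(3,5-dibromo-4-hydroxyphenyl)methyl]-4-oxocyclohexa-2,5-dien-1-yl}trifluoroborate (ipso-borate dienone) | [K+].F[B-](F)(F)C1(Cc2cc(Br)c(O)c(Br)c2)C=CC(=O)C=C1 | intermediate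
7 | 2,6-dibromo-4-[(4-hydroxyphenyl)methyl]phenol | Oc1ccc(Cc2cc(Br)c(O)c(Br)c2)cc1 | intermediate
8 | 2,6-dibromo-4-[(3-bromo-4-hydroxyphenyl)methyl]phenol | Oc1ccc(Cc2cc(Br)c(O)c(Br)c2)cc1Br | target

**Total step count:** 4. **Longest linear sequence:** 3 steps (1 to 2 to 7 to 8, or 3 to 4 to 7 to 8).

**Three steps most likely to fail**

**Step 3 (the proposed new step).**
- Risks: protodeboronation of 4 may outrun C–C bond formation. Attack may occur ortho to the OH of 4 with the boron retained. Quinone methide 5 may self-condense with 2, losing formaldehyde.
- Fallback: it uses known chemistry only, sets out from 1 and comes back to the route at 7. O-Methylation of 1 (MeI, K2CO3, DMF, 25 °C) gives 3,5-dibromo-4-methoxybenzaldehyde F1. Addition of 4-MeOC6H4MgBr (THF, 0 °C) gives rac-(3,5-dibromo-4-methoxyphenyl)(4-methoxyphenyl)methanol F2. Ionic hydrogenation (Et3SiH, CF3CO2H, CH2Cl2, 0 °C) gives 1,3-dibromo-2-methoxy-5-[(4-methoxyphenyl)methyl]benzene F3. BBr3 (CH2Cl2, −78 to 25 °C) then cleaves both methyl ethers to 7.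

**Step 4.**
- Risks: some over-bromination to the tetrabromide may occur. Oxidation at the benzylic carbon through ipso-bromination of ring A is also possible.
- Fallback: it brings the third bromine in with the nucleophile, sets out from 2 and comes back at 8. Friedel–Crafts benzylation of 2-bromoanisole (5 equiv) with 2 (CF3SO3H 10 mol %, HFIP, 25 °C) goes para to OMe and gives 2,6-dibromo-4-[(3-bromo-4-methoxyphenyl)methyl]phenol F4. BBr3 (CH2Cl2, −78 to 25 °C) then gives 8.

**Step 2.**
- Risks: the hydroxyl-bearing salt may retain KHF2 or KF. That would disturb the acid balance of step 3.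
- Fallback: it goes through a covalent ester that can be chromatographed, sets out from 3 and comes back at 4. Esterification with pinacol (MgSO4, THF, 25 °C) gives 4-(4,4,5,5-tetramethyl-1,3,2-dioxaborolan-2-yl)phenol F5. F5 is purified on silica and then treated with KF (4 equiv, aq) and L-tartaric acid (2.05 equiv) in MeCN/MeOH/THF. Filtering off potassium hydrogen tartrate leaves clean 4.

**Further compounds**
F1 | step 3 | 3,5-dibromo-4-methoxybenzaldehyde | COc1c(Br)cc(C=O)cc1Br
F2 | step 3 | rac-(3,5-dibromo-4-methoxyphenyl)(4-methoxyphenyl)methanol | COc1ccc(cc1)C(O)c1cc(Br)c(OC)c(Br)c1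
F3 | step 3 | 1,3-dibromo-2-methoxy-5-[(4-methoxyphenyl)methyl]benzene | COc1ccc(Cc2cc(Br)c(OC)c(Br)c2)cc1
F4 | step 4 | 2,6-dibromo-4-[(3-bromo-4-methoxyphenyl)methyl]phenol | COc1ccc(Cc2cc(Br)c(O)c(Br)c2)cc1Br
F5 | step 2 | 4-(4,4,5,5-tetramethyl-1,3,2-dioxaborolan-2-yl)phenol | CC1(C)OB(OC1(C)C)c1ccc(O)cc1
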